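Target: compound **20**, 2-[(E)-chloro{(2S,4aS,8aS)-2,5,5,8a-tetramethyloctahydronaphthalen-1(2H)-ylidene}methyl]-6-methoxybenzene-1,4-diol. Drimane numbering is used throughout (ring A: C1–C5, C10; ring B: C5–C10; C11 is the chlorinated carbon, C12 the methyl on C8; arene C1′–C6′).

## Analysis of the target

Compound 20 is a trans-fused decalin (rings A and B) whose C9 carries an exocyclic, fully substituted double bond to C11. C11 bears chlorine and a 2,5-dihydroxy-3-methoxyphenyl ring. There are three stereocentres, all S: C5 (H α), C10 (methyl β) and C8 (methyl β). C5 and C10 define the trans ring fusion. The C8 methyl is axial on ring B and syn to the C10 methyl, which leaves H8, not a methyl group, in the plane of the alkene beside chlorine. The alkene is E: chlorine lies on the C8 side and the aryl ring on the side of the quaternary C10. The hydroquinone is air-sensitive and must be released last. The tetrasubstituted styrenyl chloride rules out hydrogenolysis catalysts, and with a carbonyl at C8 it becomes a β-chloro enone, a vinylogous acid chloride. The hard part is a quaternary C10 directly next to a tetrasubstituted chloroalkene of fixed geometry, plus an axial methyl at C8. The route rests on three facts. C10 with its methyl group and C1 is the trisubstituted alkene of a 2,6,6-trimethylcyclohexenyl (α-ionone) unit. C9 and C11 sit at the oxidation level of an aryl alkyne. A C5–C6–C7–C8 tether lets a C10 radical reach C9 in a six-membered closure, leaving a linear C11 radical flanked unequally by C8 and C10.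

## Retrosynthetic reasoning

**Arene oxidation level.** Hydroquinone 20 is taken back to quinone 19 and then to trimethyl ether 18. Three methyl ethers survive every earlier step, and the 2′,5′ pair is para, so one oxidative demethylation followed by a mild reduction releases exactly the two hydroxyl groups of 20 and keeps the 3′-methoxy group.

**C8 methyl (C8–C12).** The methyl group of 18 is cut back to the exocyclic methylene of diene 17, and this to the ketone of β-chloro enone 16. Introducing it late means no methyl group has to go axial during ring formation. The axial C10 methyl then covers the β face of C8=C12, so hydrogen enters from the α face and the methyl ends up β.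

**C8 oxidation level.** Enone 16 comes from allylic alcohol 15 and this from silyl ether 14. The oxygen on C8 is the handle left by the way the side chain is built. Because it is oxidised, its configuration need not be controlled.

**Key disconnection (C9–C10 and C11–Cl).** Silyl ether 14 is opened to enyne 13. Cutting here removes ring B, the quaternary centre and the chloroalkene in one move and leaves a monocyclic terpene unit plus an aryl alkyne. In the forward direction a hydrogen atom must go to C1. The C10 radical must then add to C9 before it meets the chlorine-atom donor, and the resulting C11 radical must take chlorine from the C8 side.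

**Aryl–alkyne bond (C11–C1′).** Enyne 13 is divided into terminal alkyne 8 and aryl bromide 12. This keeps the route convergent and puts the arene in one step before the key step.

**C8–C9 bond.** Alkyne 8 is the silyl ether of propargylic alcohol 7, which comes from aldehyde 6 and a two-carbon acetylide. Either configuration at C8 will do.

**Terpene unit.** Aldehyde 6 is reached from alcohol 5 and acid 4. Acid 4 is the one-carbon degradation product of (S)-dihydro-α-ionone 3, obtained by conjugate reduction of (S)-α-ionone 2 from racemic α-ionone 1. Ring A, the gem-dimethyl group, the C1=C10 alkene and the C5 stereocentre are bought in this way. Only the methyl ketone carbon has to be removed.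

**Arene.** Aryl bromide 12 is the methyl ether of phenol 11, which comes from 5-bromoveratraldehyde 9 through formate 10. The formyl group is the precursor of the third oxygen and fixes the 2,3,5-pattern relative to bromine.

## Alternatives that were turned down

**Alternative 1:** intramolecular Diels–Alder reaction of a chloroallene.
- Disconnection: C5–C10 and C8–C9, so both rings come from the open-chain trienyl allene A2.
- Forward key step: on heating, the E,E-diene C5=C6–C7=C8 of A2 adds to the C9=C10 bond of the 1-aryl-1-chloroallene and gives A1, the 6,7-didehydro form of 18.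
- For it: one step makes ring A (through the tether), ring B, C5, C8, C10 and the chloroalkene. The C8 methyl arrives with the right configuration, because the outer substituents of an E,E-diene end up cis. After the key step only saturation of C6=C7 separates A1 from 18. On step count after ring formation and on C8 it is stronger than the chosen route.
- Against it: everything hangs on the allene axis. The axis must be made enantiopure and must survive heating, although a 1-aryl-1-chloroallene with an electron-rich aryl group can racemise by C–Cl ionisation. It must also steer the diene to the chlorine-bearing face. The cycloaddition joins C5, next to the quaternary C4, to the fully substituted C10, so a congested trans-fused transition state must beat the cis-fused one and the [2+2] and ene pathways of the allene.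
- Comparison: making A2 with a defined axis needs an enantioselective propargylic precursor and a stereospecific SN2′ chlorination, which is no shorter than the sequence to 13. The chosen route takes C5 from α-ionone and puts only one new stereocentre and one alkene geometry at risk in the key step. It pays for this with more steps after ring closure.

**Alternative 2:** ring expansion of a four-membered ring to the hydroquinone.
- Disconnection: the arene itself, across C5′–C6′, back to the 4-alkenyl-4-hydroxycyclobutenone A4.
- Forward key step: heating opens A4 to a dienylketene, which closes by 6π electrocyclisation between C5′ and C6′ and tautomerises to hydroquinone A3.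
- For it: the three oxygen substituents are placed with full regiocontrol and the two hydroxyl groups are already free. No oxidative demethylation is needed. On the arene it is stronger than the trimethyl ether route.
- Against it: the key step solves the easy half. In A3, C11 is a methylene group and C9 an sp3 stereocentre. The tetrasubstituted chloroalkene would have to be made afterwards by benzylic oxidation and a geometry-defining chlorination next to an oxidation-prone hydroquinone. The complete decalin with all three stereocentres must also be supplied beforehand.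
- Comparison: the chosen route builds the decalin and the chloroalkene together and handles the arene with robust methyl ether chemistry.

**Alternative 3:** formal [3+3] benzannulation.
- Disconnection: C3′–C4′ and C1′–C6′ of the arene. Three ring carbons come from the bis(silyl enol ether) A6 and three from pentamethoxypropane A7.
- Forward key step: a strong Lewis acid condenses A6 with A7 to the ortho-hydroxyaryl ketone A5.
- For it: it is convergent and the C3 partner is cheap. C11 arrives at the ketone oxidation level, closer to the chloroalkene than in A3, and the 2′-hydroxyl group is free.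
- Against it: the ketone of A5 is flanked by the neopentyl-type C9 and hydrogen-bonded to the ortho hydroxyl group. Turning it into the chloroalkene means enolisation toward C9, which erases that stereocentre and gives no control of the alkene geometry. The 5′ oxygen is still a methyl ether. The decalin again has to be supplied complete.
- Comparison: on arene construction it is about equal to the chosen route. On the chloroalkene it is weaker, because the chosen key step fixes the geometry through the shape of a linear radical rather than through an enol equilibrium.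

Key step: step 11

Assumption: racemic α-ionone is the commercial material, and its enantiomers are taken to be separable on a preparative chiral stationary phase.

Assumption: C8 is carried as a mixture of both epimers in 7, 8, 13, 14 and 15, because this centre becomes a ketone in step 13.

Remark on descriptors: the geometry "chlorine syn to C8" is Z by the sequence rule in 14–16, where oxygen on C8 raises C8 above C10. It is E from 17 onward.

## Route

Step 1
Reactants: 1 (±)-α-ionone
Product: 2 (S)-(−)-α-ionone
Conditions: preparative SFC, cellulose tris(3,5-dimethylphenylcarbamate) phase, CO2/i-PrOH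
Reagents that add atoms: none
Why: Chromatographic resolution of the racemate; the neutral conditions do not touch the doubly allylic C–H of the stereocentre, and the laevorotatory (S) enantiomer carries the configuration needed at C5.

Step 2
Reactants: 2 (S)-(−)-α-ionone
Product: 3 (S)-dihydro-α-ionone
Conditions: [(Ph3P)CuH]6 (0.35 equiv), H2O (2 equiv), degassed PhH, rt
Reagents that add atoms: none
Why: Copper hydride conjugate reduction of the enone; the isolated trisubstituted ring alkene is inert, and the neutral medium avoids deconjugation or epimerisation at the γ-stereocentre, which is no longer vinylogously acidic afterwards.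

Step 3
Reactants: 3 (S)-dihydro-α-ionone
Product: 4 3-[(1S)-2,6,6-trimethylcyclohex-2-en-1-yl]propanoic acid
Conditions: Br2, NaOH, dioxane/H2O, 0 °C → rt; acidic work-up
Reagents that add atoms: sodium hydroxide, [Na+].[OH-]
Why: Haloform degradation; the methyl group is tribrominated through the enolate and hydroxide cleaves the acyl–CBr3 bond. Hypobromite in strong base is a poor electrophile toward the isolated alkene.

Step 4
Reactants: 4 3-[(1S)-2,6,6-trimethylcyclohex-2-en-1-yl]propanoic acid
Product: 5 3-[(1S)-2,6,6-trimethylcyclohex-2-en-1-yl]propan-1-ol
Conditions: LiAlH4, THF, 0 °C → rt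
Reagents that add atoms: none
Why: Hydride reduction of the carboxylic acid to the primary alcohol; the unactivated alkene does not react.

Step 5
Reactants: 5 3-[(1S)-2,6,6-trimethylcyclohex-2-en-1-yl]propan-1-ol
Product: 6 3-[(1S)-2,6,6-trimethylcyclohex-2-en-1-yl]propanal
Conditions: Dess–Martin periodinane, NaHCO3, CH2Cl2, 0 °C → rt
Reagents that add atoms: none
Why: Dess–Martin oxidation stops at the aldehyde under buffered, non-acidic conditions; the aldehyde is used directly.

Step 6
Reactants: 6 3-[(1S)-2,6,6-trimethylcyclohex-2-en-1-yl]propanal
Product: 7 5-[(1S)-2,6,6-trimethylcyclohex-2-en-1-yl]pent-1-yn-3-ol (both C3 epimers; C3 is the later C8)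
Conditions: HC≡CMgBr, THF, 0 °C; aqueous work-up
Reagents that add atoms: ethynylmagnesium bromide, C#C[Mg]Br
Why: Grignard 1,2-addition forms the C8–C9 bond; the new carbinol centre is not controlled and need not be, since it is oxidised in step 13.

Step 7
Reactants: 7 5-[(1S)-2,6,6-trimethylcyclohex-2-en-1-yl]pent-1-yn-3-ol
Product: 8 tert-butyldimethyl({5-[(1S)-2,6,6-trimethylcyclohex-2-en-1-yl]pent-1-yn-3-yl}oxy)silane (both C3 epimers)
Conditions: TBSCl, imidazole, DMF, rt
Reagents that add atoms: tert-butyldimethylsilyl chloride, CC(C)(C)[Si](C)(C)Cl
Why: Standard silylation of a secondary alcohol; the silyl ether masks the carbinol through the coupling and the radical step.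

Step 8
Reactants: 9 3-bromo-4,5-dimethoxybenzaldehyde (5-bromoveratraldehyde)
Product: 11 3-bromo-4,5-dimethoxyphenol, via 3-bromo-4,5-dimethoxyphenyl formate 10 (not isolated)
Conditions: mCPBA, CH2Cl2, rt; then K2CO3, MeOH
Reagents that add atoms: 3-chloroperoxybenzoic acid, OOC(=O)c1cccc(Cl)c1
Why: Baeyer–Villiger (Dakin-type) oxidation; the electron-rich aryl group with a para-methoxy substituent migrates in preference to hydrogen, and the formate is cleaved by methanolysis.

Step 9
Reactants: 11 3-bromo-4,5-dimethoxyphenol
Product: 12 1-bromo-2,3,5-trimethoxybenzene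
Conditions: MeI, K2CO3, acetone, reflux
Reagents that add atoms: iodomethane, CI
Why: Williamson O-methylation of the phenoxide.

Step 10
Reactants: 8 tert-butyldimethyl({5-[(1S)-2,6,6-trimethylcyclohex-2-en-1-yl]pent-1-yn-3-yl}oxy)silane; 12 1-bromo-2,3,5-trimethoxybenzene
Product: 13 tert-butyldimethyl({1-(2,3,5-trimethoxyphenyl)-5-[(1S)-2,6,6-trimethylcyclohex-2-en-1-yl]pent-1-yn-3-yl}oxy)silane (both C3 epimers)
Conditions: PdCl2(MeCN)2 (3 mol %), XPhos (9 mol %), Cs2CO3, MeCN, 80 °C
Reagents that add atoms: none
Why: Copper-free Sonogashira coupling; the bulky electron-rich biarylphosphine lets zerovalent palladium insert into the electron-rich, ortho-methoxylated C–Br bond, and leaving out copper avoids oxidative dimerisation of the alkyne.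

Step 11
Reactants: 13 tert-butyldimethyl({1-(2,3,5-trimethoxyphenyl)-5-[(1S)-2,6,6-trimethylcyclohex-2-en-1-yl]pent-1-yn-3-yl}oxy)silane
Product: 14 (5S,10S)-8-(tert-butyldimethylsilyloxy)-11-chloro-11-(2,3,5-trimethoxyphenyl)-12-nordrim-9(11)-ene (trans-decalin; chlorine syn to C8; both C8 epimers)
Conditions: Fe(acac)3 (30 mol %), Ph(i-PrO)SiH2 (3 equiv), TsCl (3 equiv), EtOAc, 0.005 M, 40 °C
Reagents that add atoms: 4-toluenesulfonyl chloride, Cc1ccc(cc1)S(Cl)(=O)=O
Why: Proposed new method: an iron hydride formed from Fe(acac)3 and the silane transfers a hydrogen atom to C1, the less substituted end of the electron-rich C1=C10 alkene (Markovnikov sense; the aryl alkyne is a far poorer acceptor), and leaves a tertiary radical at C10. This radical closes ring B by 6-exo-dig attack on C9, which forms the C9–C10 bond and a linear, aryl-stabilised vinyl radical at C11; that radical takes chlorine from TsCl (C11–Cl), and the sulfonyl radical returns divalent iron to the trivalent state. The closest known reactions are hydrogen-atom-transfer hydrochlorination of alkenes with TsCl and atom-transfer radical cyclisations of alkyl radicals onto aryl alkynes; joining them in one operation is the untested part. The new stereocentre C10 is set by C5: with the C5 chain equatorial on ring A, C9 reaches the α lobe of the planar radical through a chair-like six-membered transition state while the β lobe is screened by the axial 4β-methyl group, so the C10 methyl becomes axial and the ring fusion trans. The alkene geometry is set when chlorine is delivered in the plane of the linear radical: the C10 flank is closed by the in-plane C1 methylene and the axial methyl of a quaternary carbon, whereas the C8 flank carries only a tertiary CH, so chlorine should arrive syn to C8. Ring closure must outrun chlorine transfer to the C10 radical, which is why TsCl is kept dilute and the temperature slightly raised. Chlorine transfer to the vinyl radical must outrun hydrogen abstraction, which is why isopropoxy(phenyl)silane in ethyl acetate replaces phenylsilane in an alcohol.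

Step 12
Reactants: 14 (5S,10S)-8-(tert-butyldimethylsilyloxy)-11-chloro-11-(2,3,5-trimethoxyphenyl)-12-nordrim-9(11)-ene
Product: 15 (5S,10S)-11-chloro-11-(2,3,5-trimethoxyphenyl)-12-nordrim-9(11)-en-8-ol (chlorine syn to C8; both C8 epimers)
Conditions: n-Bu4NF, THF, 0 °C → rt
Reagents that add atoms: none
Why: Fluoride-driven cleavage of the Si–O bond; the tetrasubstituted chloroalkene is indifferent to fluoride.

Step 13
Reactants: 15 (5S,10S)-11-chloro-11-(2,3,5-trimethoxyphenyl)-12-nordrim-9(11)-en-8-ol
Product: 16 (5S,10S)-11-chloro-11-(2,3,5-trimethoxyphenyl)-12-nordrim-9(11)-en-8-one (chlorine syn to the carbonyl carbon)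
Conditions: Dess–Martin periodinane, NaHCO3, CH2Cl2, rt
Reagents that add atoms: none
Why: Dess–Martin oxidation of the hindered allylic alcohol; both C8 epimers converge on one ketone, and the buffered, non-nucleophilic medium leaves the β-chloro enone and its geometry intact.

Step 14
Reactants: 16 (5S,10S)-11-chloro-11-(2,3,5-trimethoxyphenyl)-12-nordrim-9(11)-en-8-one
Product: 17 (5S,10S,E)-11-chloro-11-(2,3,5-trimethoxyphenyl)drima-8(12),9(11)-diene
Conditions: Cp2TiMe2, PhMe, 70 °C, dark
Reagents that add atoms: dimethyltitanocene, [CH3-].[CH3-].[Ti+4].c1cc[cH-]c1.c1cc[cH-]c1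
Why: Petasis methylenation; thermally formed Cp2Ti=CH2 reacts with the carbonyl by [2+2] and cycloreversion. It is neither basic nor nucleophilic toward C11, so enolisation toward C7 and addition–elimination at the chlorinated carbon, both likely with a phosphorus ylide, are avoided.

Step 15
Reactants: 17 (5S,10S,E)-11-chloro-11-(2,3,5-trimethoxyphenyl)drima-8(12),9(11)-diene
Product: 18 (5S,8S,10S,E)-11-chloro-11-(2,3,5-trimethoxyphenyl)drim-9(11)-ene (8β-methyl)
Conditions: H2 (1 atm), RhCl(PPh3)3 (10 mol %), PhH/EtOH, rt
Reagents that add atoms: none
Why: Homogeneous hydrogenation selective for the 1,1-disubstituted alkene; the tetrasubstituted chloroalkene is too hindered to bind and is not hydrogenolysed as it would be over Pd/C. The axial C10 methyl covers the β face of C8=C12, so hydrogen is delivered from the α face and the new methyl is β (8S).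

Step 16
Reactants: 18 (5S,8S,10S,E)-11-chloro-11-(2,3,5-trimethoxyphenyl)drim-9(11)-ene
Product: 19 2-[(E)-chloro((5S,8S,10S)-drim-9(11)-en-11-ylidene... 8β-methyl decalinylidene)methyl]-6-methoxy-1,4-benzoquinone
Conditions: (NH4)2Ce(NO3)6, MeCN/H2O, 0 °C
Reagents that add atoms: water, O
Why: Oxidative demethylation of the para 2′,5′-dimethoxy pair by tetravalent cerium through the arene radical cation, attack of water and loss of two molecules of methanol; the para-quinone keeps the 3′-methoxy group, and the twisted, chlorine-bearing alkene is not electron-rich enough to compete.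

Step 17
Reactants: 19 2-methoxy-6-substituted 1,4-benzoquinone (as in step 16)
Product: 20 2-[(E)-chloro{(2S,4aS,8aS)-2,5,5,8a-tetramethyloctahydronaphthalen-1(2H)-ylidene}methyl]-6-methoxybenzene-1,4-diol (target)
Conditions: Na2S2O4, EtOAc/H2O, rt, under argon
Reagents that add atoms: none
Why: Two-electron reduction of the quinone to the hydroquinone by dithionite; the C–Cl bond and the alkene are untouched, and air is excluded to keep the product from reoxidising.

## Compound list

1 | (±)-α-ionone, (E)-4-(2,6,6-trimethylcyclohex-2-en-1-yl)but-3-en-2-one, racemic | CC1=CCCC(C)(C)C1/C=C/C(C)=O | starting material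
2 | (S)-(−)-α-ionone | CC1=CCCC(C)(C)[C@@H]1/C=C/C(C)=O | intermediate
3 | (S)-dihydro-α-ionone, 4-[(1S)-2,6,6-trimethylcyclohex-2-en-1-yl]butan-2-one | CC1=CCCC(C)(C)[C@@H]1CCC(C)=O | intermediate
4 | 3-[(1S)-2,6,6-trimethylcyclohex-2-en-1-yl]propanoic acid | CC1=CCCC(C)(C)[C@@H]1CCC(O)=O | intermediate
5 | 3-[(1S)-2,6,6-trimethylcyclohex-2-en-1-yl]propan-1-ol | CC1=CCCC(C)(C)[C@@H]1CCCO | intermediate
6 | 3-[(1S)-2,6,6-trimethylcyclohex-2-en-1-yl]propanal | CC1=CCCC(C)(C)[C@@H]1CCC=O | intermediate
7 | 5-[(1S)-2,6,6-trimethylcyclohex-2-en-1-yl]pent-1-yn-3-ol, both C3 epimers | CC1=CCCC(C)(C)[C@@H]1CCC(O)C#C | intermediate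
8 | tert-butyldimethyl({5-[(1S)-2,6,6-trimethylcyclohex-2-en-1-yl]pent-1-yn-3-yl}oxy)silane, both C3 epimers | CC1=CCCC(C)(C)[C@@H]1CCC(O[Si](C)(C)C(C)(C)C)C#C | intermediate
9 | 3-bromo-4,5-dimethoxybenzaldehyde (5-bromoveratraldehyde) | COc1cc(C=O)cc(Br)c1OC | starting material
10 | 3-bromo-4,5-dimethoxyphenyl formate (not isolated) | COc1cc(OC=O)cc(Br)c1OC | intermediate
11 | 3-bromo-4,5-dimethoxyphenol | COc1cc(O)cc(Br)c1OC | intermediate
12 | 1-bromo-2,3,5-trimethoxybenzene | COc1cc(OC)cc(Br)c1OC | intermediate
13 | tert-butyldimethyl({1-(2,3,5-trimethoxyphenyl)-5-[(1S)-2,6,6-trimethylcyclohex-2-en-1-yl]pent-1-yn-3-yl}oxy)silane, both C3 epimers (key-step precursor) | CC1=CCCC(C)(C)[C@@H]1CCC(O[Si](C)(C)C(C)(C)C)C#Cc1cc(OC)cc(OC)c1OC | intermediate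
14 | (5S,10S)-8-(tert-butyldimethylsilyloxy)-11-chloro-11-(2,3,5-trimethoxyphenyl)-12-nordrim-9(11)-ene, trans-decalin, chlorine syn to C8 (Z), both C8 epimers (key-step product) | Cl/C(c1cc(OC)cc(OC)c1OC)=C1\C(O[Si](C)(C)C(C)(C)C)CC[C@H]2C(C)(C)CCC[C@]12C | intermediate
15 | (5S,10S)-11-chloro-11-(2,3,5-trimethoxyphenyl)-12-nordrim-9(11)-en-8-ol, chlorine syn to C8 (Z), both C8 epimers | Cl/C(c1cc(OC)cc(OC)c1OC)=C1\C(O)CC[C@H]2C(C)(C)CCC[C@]12C | intermediate
16 | (5S,10S)-11-chloro-11-(2,3,5-trimethoxyphenyl)-12-nordrim-9(11)-en-8-one, chlorine syn to C8 (Z) | Cl/C(c1cc(OC)cc(OC)c1OC)=C1\C(=O)CC[C@H]2C(C)(C)CCC[C@]12C | intermediate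
17 | (5S,10S,E)-11-chloro-11-(2,3,5-trimethoxyphenyl)drima-8(12),9(11)-diene | Cl/C(c1cc(OC)cc(OC)c1OC)=C1\C(=C)CC[C@H]2C(C)(C)CCC[C@]12C | intermediate
18 | (5S,8S,10S,E)-11-chloro-11-(2,3,5-trimethoxyphenyl)drim-9(11)-ene, 8β-methyl | COc1cc(OC)cc(/C(Cl)=C2/[C@@H](C)CC[C@H]3C(C)(C)CCC[C@]23C)c1OC | intermediate
19 | 2-[(E)-chloro{(2S,4aS,8aS)-2,5,5,8a-tetramethyloctahydronaphthalen-1(2H)-ylidene}methyl]-6-methoxy-1,4-benzoquinone | COC1=CC(=O)C=C(/C(Cl)=C2/[C@@H](C)CC[C@H]3C(C)(C)CCC[C@]23C)C1=O | intermediate
20 | 2-[(E)-chloro{(2S,4aS,8aS)-2,5,5,8a-tetramethyloctahydronaphthalen-1(2H)-ylidene}methyl]-6-methoxybenzene-1,4-diol | COc1cc(O)cc(/C(Cl)=C2/[C@@H](C)CC[C@H]3C(C)(C)CCC[C@]23C)c1O | target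

## Step count and least certain steps

Total: 17 steps. Longest linear sequence: 15 steps (steps 1–7 and 10–17, from racemic α-ionone). The arene branch adds steps 8 and 9.

**Step 11 (key step).** Four processes can divert it.
- Chlorine transfer to the C10 radical before ring closure. The 6-exo-dig closure is not fast, and the two rates are of similar order at ordinary donor concentrations.
- A 1,5-hydrogen shift from C8–H to C10. That C–H bond is propargylic and next to oxygen.
- Hydrogen capture by the vinyl radical from the silane or the medium.
- Loss of selectivity: closure through the β lobe (cis fusion), or chlorine delivery from the C10 side for the epimer whose silyloxy group lies in the alkene plane.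

Fallback (known chemistry, polar ring closure): it sets out from 13 and returns at 14. The ring alkene is hydrochlorinated on purpose under the cobalt variant of the hydrogen-atom-transfer reaction (Co(BF4)2·6H2O with a salicylaldimine ligand, t-BuOOH as activator, PhSiH3, excess TsCl at high concentration, EtOH, rt). Chlorine transfer should outrun ring closure there and give the tertiary chloride tert-butyl({5-[(1S)-2-chloro-2,6,6-trimethylcyclohexyl]-1-(2,3,5-trimethoxyphenyl)pent-1-yn-3-yl}oxy)dimethylsilane F1 (epimers at the chlorinated carbon, of no consequence). SnCl4 in CH2Cl2 at −78 °C then ionises the C10–Cl bond. C9 of the alkyne attacks the C10 cation in a chair-like cation–alkyne cyclisation that should give the trans fusion, and the linear aryl-stabilised vinyl cation at C11 takes chloride back on the open C8 flank to give 14. Both halves are established reaction types: Markovnikov hydrochlorination with TsCl, and Lewis acid-mediated addition of a tertiary alkyl chloride across an aryl alkyne. The Lewis acid is kept mild and cold because the propargylic silyl ether can also ionise.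

**Step 15.** Hydrogen may add across the twisted diene in a 1,4 sense. Coordination of the diene may stall the catalyst. Attack on the β face would give the 8α-methyl epimer.

Fallback: it sets out from 17 and returns at 18. Hydroboration with 9-BBN (THF, rt) places boron on C12 and hydrogen on the α face of C8, with the bulky borane sharpening the facial preference. Oxidation with NaBO3·4H2O should give (5S,8S,10S,E)-11-chloro-11-(2,3,5-trimethoxyphenyl)drim-9(11)-en-12-ol F2. Tosylation (TsCl, pyridine) gives its 12-(4-toluenesulfonate) F3, and LiEt3BH in THF displaces the sulfonate by hydride to leave the 8β-methyl group of 18.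

**Step 14.** The titanium methylidene may fail to engage the hindered, cross-conjugated carbonyl. Prolonged heating may scramble the geometry of the β-chloro enone.

Fallback: it sets out from 16 and returns at 17. Me3SiCH2Li with CeCl3 (THF, −78 °C) adds 1,2 to the ketone; the organocerium is small, strongly nucleophilic and hardly basic. This should give (5S,10S)-11-chloro-11-(2,3,5-trimethoxyphenyl)-8-[(trimethylsilyl)methyl]-12-nordrim-9(11)-en-8-ol F4. KH in THF then triggers Peterson elimination to the exocyclic alkene of 17.

**Step 16.** Oxidation may go past the quinone, may reach the styrenyl alkene, or may take the ortho 2′,3′ pair instead of the para pair.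

Fallback: it sets out from 18 and returns at 19. BCl3 (CH2Cl2, −78 → 0 °C) should cleave only the 2′-methoxy group, which is flanked on both sides and twisted out of conjugation. This gives 2-[(E)-chloro{(2S,4aS,8aS)-2,5,5,8a-tetramethyloctahydronaphthalen-1(2H)-ylidene}methyl]-4,6-dimethoxyphenol F5. This para-methoxyphenol is then oxidised under much milder conditions (PhI(OAc)2, MeCN/H2O, 0 °C) to quinone 19.

**Step 3.** Electrophilic bromine may add to the trisubstituted ring alkene (bromohydrin formation) while the methyl ketone is being degraded.

Fallback: it sets out from 3 and returns at 6, bypassing 4 and 5. Kinetic deprotonation of the methyl group (LiN(i-Pr)2, THF, −78 °C) and oxidation of the enolate with 2-(phenylsulfonyl)-3-phenyloxaziridine should give 1-hydroxy-4-[(1S)-2,6,6-trimethylcyclohex-2-en-1-yl]butan-2-one F6. NaBH4 in MeOH reduces it to 4-[(1S)-2,6,6-trimethylcyclohex-2-en-1-yl]butane-1,2-diol F7. NaIO4 in THF/H2O cleaves the diol to aldehyde 6 without touching the alkene.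

## Further compounds

F1 | step 11 | tert-butyl({5-[(1S)-2-chloro-2,6,6-trimethylcyclohexyl]-1-(2,3,5-trimethoxyphenyl)pent-1-yn-3-yl}oxy)dimethylsilane, epimers at the chlorinated carbon and at the carbinol carbon | CC1(Cl)CCCC(C)(C)[C@@H]1CCC(O[Si](C)(C)C(C)(C)C)C#Cc1cc(OC)cc(OC)c1OC
F2 | step 15 | (5S,8S,10S,E)-11-chloro-11-(2,3,5-trimethoxyphenyl)drim-9(11)-en-12-ol | COc1cc(OC)cc(/C(Cl)=C2/[C@@H](CO)CC[C@H]3C(C)(C)CCC[C@]23C)c1OC
F3 | step 15 | (5S,8S,10S,E)-11-chloro-11-(2,3,5-trimethoxyphenyl)drim-9(11)-en-12-yl 4-toluenesulfonate | COc1cc(OC)cc(/C(Cl)=C2/[C@@H](COS(=O)(=O)c4ccc(C)cc4)CC[C@H]3C(C)(C)CCC[C@]23C)c1OC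
F4 | step 14 | (5S,10S)-11-chloro-11-(2,3,5-trimethoxyphenyl)-8-[(trimethylsilyl)methyl]-12-nordrim-9(11)-en-8-ol, chlorine syn to C8, C8 epimers | Cl/C(c1cc(OC)cc(OC)c1OC)=C1\C(O)(C[Si](C)(C)C)CC[C@H]2C(C)(C)CCC[C@]12C
F5 | step 16 | 2-[(E)-chloro{(2S,4aS,8aS)-2,5,5,8a-tetramethyloctahydronaphthalen-1(2H)-ylidene}methyl]-4,6-dimethoxyphenol | COc1cc(OC)cc(/C(Cl)=C2/[C@@H](C)CC[C@H]3C(C)(C)CCC[C@]23C)c1O
F6 | step 3 | 1-hydroxy-4-[(1S)-2,6,6-trimethylcyclohex-2-en-1-yl]butan-2-one | CC1=CCCC(C)(C)[C@@H]1CCC(=O)CO
F7 | step 3 | 4-[(1S)-2,6,6-trimethylcyclohex-2-en-1-yl]butane-1,2-diol, C2 epimers | CC1=CCCC(C)(C)[C@@H]1CCC(O)CO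
A1 | alternative 1 | (5S,8S,10S,E)-11-chloro-11-(2,3,5-trimethoxyphenyl)drima-6,9(11)-diene (6,7-didehydro form of 18) | COc1cc(OC)cc(/C(Cl)=C2/[C@@H](C)C=C[C@H]3C(C)(C)CCC[C@]23C)c1OC
A2 | alternative 1 | 1-[(8E,10E)-1-chloro-3,7,7-trimethyldodeca-1,2,8,10-tetraen-1-yl]-2,3,5-trimethoxybenzene, single allene axis (chlorine turned toward the diene) | COc1cc(OC)cc(C(Cl)=[C@@]=C(C)CCCC(C)(C)/C=C/C=C/C)c1OC
A3 | alternative 2 | 2-(8β-methyldriman-11-yl)-6-methoxyhydroquinone | C[C@H]1CC[C@H]2C(C)(C)CCC[C@]2(C)[C@H]1Cc1cc(O)cc(OC)c1O
A4 | alternative 2 | 4-hydroxy-3-methoxy-4-[3-(8β-methyldriman-9-yl)prop-1-en-2-yl]cyclobut-2-en-1-one, carbinol epimers | C[C@H]1CC[C@H]2C(C)(C)CCC[C@]2(C)[C@H]1CC(=C)C3(O)C(OC)=CC3=O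
A5 | alternative 3 | (2-hydroxy-3,5-dimethoxyphenyl) 8β-methyldriman-9-yl ketone | C[C@H]1CC[C@H]2C(C)(C)CCC[C@]2(C)[C@H]1C(=O)c1cc(OC)cc(OC)c1O
A6 | alternative 3 | 4-methoxy-1-(8β-methyldriman-9-yl)-1,3-bis(trimethylsilyloxy)buta-1,3-diene, alkene geometries open | C[C@H]1CC[C@H]2C(C)(C)CCC[C@]2(C)[C@H]1C(O[Si](C)(C)C)=CC(O[Si](C)(C)C)=COC
A7 | alternative 3 | 1,1,2,3,3-pentamethoxypropane | COC(OC)C(OC)C(OC)OC
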